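The earlier runs and the new flask are calculated with constants of no real substance, and the scatter is random.

Q is the species to watch in this flask, charged at 0.190 M against 1.9 M of Z and 1.94 M of L, and you need dp and c at 20 min.

in all of them: L 1.94 M
- dawn: Z 1.3 M; Q 0.19 M; run made earlier
- spring: Z 2.8 M; Q 0.19 M; run made earlier
- flask: Z 1.9 M; Q 0.190 M; time 20 min

- dawn (time / min: X / %, Z / %): 3.00: 22.8, 63.2; 6.00: 37.1, 48.7; 10.0: 46.1, 39.2; 12.0: 51.6, 36.8; 15.0: 53.8, 31.1; 20.0: 58.3, 26.4
- spring (time / min: X / %, Z / %): 3.00: 22.0, 71.7; 6.00: 32.8, 59.9; 10.0: 40.6, 51.7; 12.0: 41.5, 51.5; 15.0: 45.1, 47.9; 20.0: 46.3, 45.8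

(scatter of a reading: 1 percentage point)

* average number of monomer units in a chain (unreacted monomers counted as chains of one) at 20 min
* part of the Z that has reacted at 20 min

- each molecule carries two end groups: a chain counts once for every two ends that are left, dead ends included; the units are half of the end groups of the two monomers charged
- a link that another step uses up counts as cut, two dead ends; so do two ends of one kind that react with each other

Turn the Z charge first, since the earlier runs changed it while holding L and Q. If Q takes Z one for one, the Z lost without forming X should stay the same amount whatever Z you charge, and the readings at 20.0 min show 0.199 M in the dawn run and 0.221 M in the spring run, close to the 0.19 M of Q. So the toll T, Q charged over Z charged, is 10.0 % in this flask, and c is T plus X as a percentage of Z. More Z lowers T and also the share of Z in X, which reads 58.3 % at dawn, more than the 46.3 % of spring. L stood at 1.94 M in both runs, so they leave the effect of its charge untested. Turning Q up raises T by hand, taking Z away from X. My own straight interpolation on Z puts X at 53.5 %, so my c is 63.5 %. Each link removes two of the S end groups charged, so dp = S/(S − 2X), with X in M, and mine is 2.13.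

The forecast, holding that “Q quickly and stoichiometrically kills Z”, gives dp 2.13 (2.04 to 2.23) and c 64 % (61 % to 67 %).

This flask gives dp 2.20 and c 65.1 %, with Q, the limiting reagent of its side step, down to 0 % of its charge.

    2 Z → D (k = 1.20 × 10⁻⁵ /M/min)
    Z + L ⇌ X + E (K = 61.0, k = 0.0590 /M/min)
    Z + Q → G (k = 0.760 /M/min)
    L → J (k = 0.0360 /min)

Taking T from c leaves 55.1 %, and X stands at 55.1 %. A neighbour flask charged with 0.76 M of Q has T at 40.0 % and reaches c 81.6 %, higher than this flask, which leaves 41.6 % for X; there X stands at 41.6 % and dp falls to 1.70.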